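**Retrosynthetic overview**
1. Feature: apart from its two catechol rings (both bought), kukoamine A is an acyclic, constitutionally symmetric chain N1–C2–C3–C4–N5–(CH2)4–N10–C11–C12–C13–N14. Each acylated outer nitrogen (N1, N14) is separated from an inner secondary amine nitrogen (N5, N10) by exactly three carbons.
2. Key disconnection: this N–CH2CH2CH2–N unit is the hydrogenated form of an enamide N–CH=CH–CH2–N. That enamide is the anti-Markovnikov adduct of a primary amide N–H to the terminal alkyne of an N-propargyl amine, so N1–C2 and C13–N14 are cut together.
3. Fragments: two molecules of O,O'-dibenzyl dihydrocaffeamide and one N,N'-di-Boc-N,N'-dipropargylputrescine. The inner nitrogens come from putrescine and the outer ones from the amide, so no selective acylation of a tetraamine is needed.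
4. Fragment syntheses: putrescine → bis-carbamate → double propargylation; dihydrocaffeic acid → perbenzylation → ammonolysis.
5. Endgame and rings: one hydrogenation saturates both enamides and frees both catechols, and acid then unmasks N5 and N10. No ring is formed at any stage.

Key step: step 5

Remark 1: kukoamine A has no stereocentre and no stereogenic double bond, so it is achiral and needs no enantioselective step. Only the transient enamide geometry in 8 and 9 is specified.
Remark 2: in the two-directional protecting-group steps (1–3, 6, 7) both ends react in one operation and the half-reacted species are not numbered. The mono-adduct is listed for the key step, because there the second addition is a separate catalytic event on a changed substrate.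

Step 1
Reactants: 1 butane-1,4-diamine (putrescine)
Product: 2 di-tert-butyl butane-1,4-diyldicarbamate (N,N'-di-Boc-putrescine)
Conditions: Boc2O (2.2 equiv), CH2Cl2, 0 °C → rt
Reagents that add atoms: di-tert-butyl dicarbonate, CC(C)(C)OC(=O)OC(=O)OC(C)(C)C
Why: Standard N-Boc protection (nucleophilic acyl substitution of the primary amines on the dicarbonate) should go to completion at both ends and leaves each future inner nitrogen as a non-basic carbamate with exactly one N–H for the next alkylation.

Step 2
Reactants: 2 N,N'-di-Boc-putrescine; 3 3-bromoprop-1-yne (propargyl bromide)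
Product: 4 di-tert-butyl butane-1,4-diylbis(prop-2-yn-1-ylcarbamate) (N,N'-di-Boc-N,N'-dipropargylputrescine)
Conditions: NaH (2.4 equiv), DMF, 0 °C; then 3 (80 wt % in toluene, 2.6 equiv), 0 °C → rt; cold aqueous NH4Cl quench
Reagents that add atoms: propargyl bromide (3), C#CCBr
Why: SN2 N-alkylation of the sodium carbamates with an unhindered propargylic bromide is routine, cannot over-alkylate because each nitrogen carries only one hydrogen, and with a small excess of base at or below room temperature should not trigger propargyl-to-allenyl isomerisation.

Step 3
Reactants: 5 3-(3,4-dihydroxyphenyl)propanoic acid (dihydrocaffeic acid)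
Product: 6 benzyl 3-[3,4-bis(benzyloxy)phenyl]propanoate
Conditions: BnBr (3.5 equiv), K2CO3 (4 equiv), DMF, 60 °C, N2
Reagents that add atoms: benzyl bromide, BrCc1ccccc1
Why: Williamson ether synthesis at both phenols and SN2 esterification of the carboxylate take place in one operation with excess benzyl bromide, the inert atmosphere protecting the catecholate from autoxidation until it is capped.

Step 4
Reactants: 6 benzyl 3-[3,4-bis(benzyloxy)phenyl]propanoate
Product: 7 3-[3,4-bis(benzyloxy)phenyl]propanamide
Conditions: NH3 (7 M in MeOH, large excess), sealed vessel, 70 °C; trituration of the solid amide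
Reagents that add atoms: ammonia, N
Why: Ammonolysis (nucleophilic acyl substitution) of an unhindered ester by a large excess of ammonia under pressure should give the crystalline primary amide, the aryl benzyl ethers being inert to ammonia.

Step 5
Reactants: 4 N,N'-di-Boc-N,N'-dipropargylputrescine (1 equiv); 7 3-[3,4-bis(benzyloxy)phenyl]propanamide (two molecules incorporated, 3 equiv used)
Product: 9 N5,N10-di-Boc-tetra-O-benzyl-(2Z,12Z)-2,3,12,13-tetradehydrokukoamine A (bis-(Z)-enamide; each end ArCH2CH2C(O)NH–CH=CH–CH2–N(Boc)– on a (CH2)4 bridge; Ar = 3,4-(BnO)2C6H3), via mono-(Z)-enamide monoalkyne 8 (not isolated)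
Conditions: 7 (3.0 equiv), [Ru(η3-2-methylallyl)2(cod)] (10 mol %), 1,4-bis(dicyclohexylphosphino)butane (dcypb, 12 mol %), Yb(OTf)3 (8 mol %), H2O (12 equiv), DMF, 60 °C, Ar; 4 added by syringe pump over several hours; chromatography removes Ru and phosphine residues and returns unreacted 7
Reagents that add atoms: none
Why: The Ru(II)–dcypb species released from the methallyl precatalyst binds the primary amide as an N-bound amidate and converts the terminal alkyne by a 1,2-hydrogen shift into a vinylidene Ru=C=CH–CH2N(Boc)R with an electrophilic metal-bound carbon; migration of the amidate nitrogen to that carbon and protonolysis of the alkenyl–Ru bond release the enamide with nitrogen on the former terminal carbon, and the cycle repeats at the second alkyne of 8, all atoms of 4 and of two molecules of 7 ending up in 9. The closest known reaction type is the ruthenium/Lewis-acid-catalysed anti-Markovnikov hydroamidation of terminal alkynes with primary amides to secondary (Z)-enamides, run here under its usual catalyst system on a diyne. No ring closes and no stereocentre is formed; the Z geometry imposed by the bulky chelating phosphine, and any later E/Z or positional drift of the C=C bond within the N–C3–N unit, do not matter because step 6 saturates it. Regioselectivity rests on the vinylidene pathway, which only a C≡C–H terminus can enter and which delivers the nucleophile only to the terminal carbon, so N1–C2 and C13–N14 form rather than branched enamides. Single N-vinylation of each amide is secured by the lower nucleophilicity and greater bulk of the secondary enamide and by keeping 7 in excess through slow addition of 4, which also holds down alkyne–alkyne dimerisation. The medium contains no base, so the propargyl carbamate has no path to an allenamide, and Yb(OTf)3 solvated by DMF and water should be too weak a Lewis acid to cleave Boc or ionise the allylic C–N bond of the product.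

Step 6
Reactants: 9 bis-(Z)-enamide
Product: 10 N5,N10-di-Boc-kukoamine A
Conditions: H2 (1 atm), 10 % Pd/C, THF–MeOH 1:1, rt; filtration and short chromatography under Ar
Reagents that add atoms: none
Why: Heterogeneous catalytic hydrogenation saturates the two disubstituted enamide C=C bonds and hydrogenolyses the four aryl benzyl ethers in one operation, while Boc groups and amides are inert, the neutral medium avoids acid-induced loss of the allylic nitrogen from the enamide, and the carbamate-masked inner nitrogens cannot inhibit the palladium as free amines would.

Step 7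
Reactants: 10 N5,N10-di-Boc-kukoamine A
Product: 12 kukoamine A (free base), via kukoamine A dihydrochloride 11 (not isolated)
Conditions: HCl (4 M in 1,4-dioxane), 0 °C → rt, evaporate; then NaOMe (2.0 equiv), degassed MeOH, 0 °C, Ar; desalting on Sephadex LH-20 (degassed MeOH)
Reagents that add atoms: hydrogen chloride, Cl (its chloride is held only in 11 and leaves again on neutralisation)
Why: Acidolysis of the tert-butyl carbamates (loss of the tert-butyl cation as isobutene, then decarboxylation) spares the secondary amides and the catechols, and exactly two equivalents of methoxide under argon then discharge the two ammonium chlorides without leaving excess base that would promote catechol autoxidation.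

**Compound list**
1 | butane-1,4-diamine (putrescine) | NCCCCN | starting material
2 | di-tert-butyl butane-1,4-diyldicarbamate | CC(C)(C)OC(=O)NCCCCNC(=O)OC(C)(C)C | intermediate
3 | 3-bromoprop-1-yne (propargyl bromide) | C#CCBr | starting material
4 | di-tert-butyl butane-1,4-diylbis(prop-2-yn-1-ylcarbamate) | C#CCN(C(=O)OC(C)(C)C)CCCCN(C(=O)OC(C)(C)C)CC#C | intermediate
5 | 3-(3,4-dihydroxyphenyl)propanoic acid (dihydrocaffeic acid) | OC(=O)CCc1ccc(O)c(O)c1 | starting material
6 | benzyl 3-[3,4-bis(benzyloxy)phenyl]propanoate | O=C(OCc1ccccc1)CCc1ccc(OCc2ccccc2)c(OCc2ccccc2)c1 | intermediate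
7 | 3-[3,4-bis(benzyloxy)phenyl]propanamide | NC(=O)CCc1ccc(OCc2ccccc2)c(OCc2ccccc2)c1 | intermediate
8 | mono-(Z)-enamide monoalkyne (one end of 4 hydroamidated, the other still propargyl) | C#CCN(C(=O)OC(C)(C)C)CCCCN(C(=O)OC(C)(C)C)C/C=C\NC(=O)CCc1ccc(OCc2ccccc2)c(OCc2ccccc2)c1 | intermediate
9 | N5,N10-di-Boc-tetra-O-benzyl-(2Z,12Z)-2,3,12,13-tetradehydrokukoamine A | O=C(CCc1ccc(OCc2ccccc2)c(OCc2ccccc2)c1)N/C=C\CN(C(=O)OC(C)(C)C)CCCCN(C(=O)OC(C)(C)C)C/C=C\NC(=O)CCc1ccc(OCc2ccccc2)c(OCc2ccccc2)c1 | intermediate
10 | N5,N10-di-Boc-kukoamine A | O=C(CCc1ccc(O)c(O)c1)NCCCN(C(=O)OC(C)(C)C)CCCCN(C(=O)OC(C)(C)C)CCCNC(=O)CCc1ccc(O)c(O)c1 | intermediate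
11 | kukoamine A dihydrochloride | O=C(CCc1ccc(O)c(O)c1)NCCCNCCCCNCCCNC(=O)CCc1ccc(O)c(O)c1.Cl.Cl | intermediate
12 | kukoamine A | O=C(CCc1ccc(O)c(O)c1)NCCCNCCCCNCCCNC(=O)CCc1ccc(O)c(O)c1 | target

Total step count: 7. Longest linear sequence: 5 steps (1 → 2 → 4 → 9 → 10 → 12, or equally 5 → 6 → 7 → 9 → 10 → 12).

**Steps most likely to fail**

First, step 5. Three processes threaten it:
- The diyne may be consumed by ruthenium-catalysed alkyne–alkyne dimerisation or oligomerisation before both ends have met an amide.
- The reaction may stall after the first addition, because carbamate or enamide carbonyl groups chelate the metal.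
- The Lewis acid and water may slowly hydrolyse the enamide.

The fallback sets out from 4 and 7 and returns to the route at 10. It makes the same two N–C bonds by cross-coupling instead of addition. Hydrozirconation of both alkynes of 4 with Cp2Zr(H)Cl (THF, rt) should give the bis[(E)-alkenylzirconocene chloride] F1. This is quenched in the flask with I2 at 0 °C to the bis-(E)-vinyl iodide F2. Copper-catalysed Goldberg-type N-vinylation of 7 (2.4 equiv) with F2 (CuI, N,N'-dimethylethylenediamine, Cs2CO3, THF, 65 °C) proceeds with retention of geometry. It should give the bis-(E)-enamide F3, the geometrical isomer of 9. Under the conditions of step 6, F3 is saturated and debenzylated to 10.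

Second, step 6. Three processes threaten it:
- The allylic C4–N5 and C11–N10 bonds may be cleaved hydrogenolytically on palladium in competition with saturation of the enamides.
- Traces of ruthenium and phosphine from step 5 may poison the heterogeneous catalyst.
- Removal of the four benzyl ethers may be incomplete.

The fallback sets out from 9 and returns at 11. It separates the two tasks and dispenses with palladium. Homogeneous hydrogenation with a cationic rhodium bisphosphine catalyst ([Rh(cod)(dppb)]BF4, H2 5 bar, CH2Cl2–MeOH) binds enamides through C=C and the amide oxygen and touches neither benzyl ethers nor allylic C–N bonds. It should give the saturated tetra-O-benzyl-N5,N10-di-Boc-kukoamine A F4. Treatment with BCl3 and pentamethylbenzene as benzyl-cation scavenger (CH2Cl2, −78 → 0 °C) cleaves the four aryl benzyl ethers. A methanol quench and stirring at rt follow, and the HCl generated on quenching completes carbamate cleavage. This delivers 11, which is neutralised as in step 7.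

Third, step 4. Ammonolysis of the unactivated ester may be sluggish and incomplete, forcing long heating under pressure. The fallback sets out from 6 and returns at 7. It replaces direct ammonolysis by hydrolysis and carboxyl activation. Saponification (LiOH, THF–H2O, then dilute HCl) should give 3-[3,4-bis(benzyloxy)phenyl]propanoic acid F5. Carbonyldiimidazole (THF, rt) converts it in the flask into the acyl imidazolide F6. Concentrated aqueous ammonia at 0 °C then gives 7.

**Further compounds**
F1 | step 5 | bis[(E)-alkenylzirconocene chloride] from double hydrozirconation of 4 (Cp drawn σ-bonded) | Cl[Zr](C1C=CC=C1)(C1C=CC=C1)/C=C/CN(C(=O)OC(C)(C)C)CCCCN(C(=O)OC(C)(C)C)C/C=C/[Zr](Cl)(C1C=CC=C1)C1C=CC=C1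
F2 | step 5 | di-tert-butyl butane-1,4-diylbis{[(E)-3-iodoprop-2-en-1-yl]carbamate} | I/C=C/CN(C(=O)OC(C)(C)C)CCCCN(C(=O)OC(C)(C)C)C/C=C/I
F3 | step 5 | N5,N10-di-Boc-tetra-O-benzyl-(2E,12E)-2,3,12,13-tetradehydrokukoamine A | O=C(CCc1ccc(OCc2ccccc2)c(OCc2ccccc2)c1)N/C=C/CN(C(=O)OC(C)(C)C)CCCCN(C(=O)OC(C)(C)C)C/C=C/NC(=O)CCc1ccc(OCc2ccccc2)c(OCc2ccccc2)c1
F4 | step 6 | tetra-O-benzyl-N5,N10-di-Boc-kukoamine A | O=C(CCc1ccc(OCc2ccccc2)c(OCc2ccccc2)c1)NCCCN(C(=O)OC(C)(C)C)CCCCN(C(=O)OC(C)(C)C)CCCNC(=O)CCc1ccc(OCc2ccccc2)c(OCc2ccccc2)c1
F5 | step 4 | 3-[3,4-bis(benzyloxy)phenyl]propanoic acid | OC(=O)CCc1ccc(OCc2ccccc2)c(OCc2ccccc2)c1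
F6 | step 4 | 1-{3-[3,4-bis(benzyloxy)phenyl]propanoyl}imidazole | O=C(CCc1ccc(OCc2ccccc2)c(OCc2ccccc2)c1)n1ccnc1
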